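**Strategy.** The bicyclo[3.3.1]nonane-2,4,9-trione is opened at C5–C6, the bond from the prenyl-bearing bridgehead C5 (between C4 and C9) to the ring CH2. Its precursor is an achiral aromatic ether: a 3,5-diprenyl acylphloroglucinol alkylated on O4 by an (E)-2-(hydroxymethyl)acrylate that carries the future C8 methyl and homoprenyl groups. In one operation a catalyst-controlled dearomative Claisen shift joins C1 to C8 (vicinal quaternary pair) and uncovers an α-methylene ester, and the second prenyl-bearing ring carbon C5, 1,3 to C1 across the C9 carbonyl of the phloroglucinol-derived ring, then adds to its CH2 (C6). The ester carbon becomes C1′ of the geranyl chain; C7 is fixed afterwards by epimerisation of the derived aldehyde.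

Key step: step 6

Remark: atoms are numbered as in the bicyclic core (C1 and C5 bridgeheads, C9 bridging carbonyl, C3 aroyl-bearing carbon, C6 ring CH2, C7, C8; C1′ is the geranyl CH2 on C7), and the enantiomer of the chiral ligand in step 6 is taken to be the one that gives the configuration shown.

Step 1
Reactants: 1 3-hydroxybenzoic acid
Product: 2 3-(tosyloxy)benzoic acid
Conditions: TsCl, aq. NaOH, THF, 0 °C to rt; then HCl
Reagents that add atoms: p-toluenesulfonyl chloride, Cc1ccc(cc1)S(=O)(=O)Cl
Why: Schotten–Baumann O-sulfonylation of the phenoxide should give an aryl tosylate that tolerates Lewis acid, cold aqueous base, hydride and Pd(0), while any mixed carboxylic–sulfonic anhydride is hydrolysed back to the acid.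

Step 2
Reactants: 2 3-(tosyloxy)benzoic acid; 3 phloroglucinol
Product: 5 (2,4,6-trihydroxyphenyl)[3-(tosyloxy)phenyl]methanone, via acid chloride 4 (not isolated)
Conditions: (COCl)2, cat. DMF, CH2Cl2, rt; then 3, AlCl3, PhNO2, 0 °C to rt
Reagents that add atoms: none
Why: Friedel–Crafts acylation of the symmetrical, highly activated triphenol should stop after one acylation because the chelated ketone deactivates the ring.

Step 3
Reactants: 5 (2,4,6-trihydroxyphenyl)[3-(tosyloxy)phenyl]methanone; 6 prenyl bromide
Product: 7 [2,4,6-trihydroxy-3,5-bis(3-methylbut-2-en-1-yl)phenyl][3-(tosyloxy)phenyl]methanone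
Conditions: 6 (2.1 equiv), 10% aq. KOH, 0 °C
Reagents that add atoms: none
Why: C-alkylation of the acylphloroglucinol polyanion in water should take place at the two free ring carbons, the usual entry to 3,5-diprenyl acylphloroglucinols, because the hydrogen-bonding solvent suppresses O-alkylation.

Step 4
Reactants: 8 methyl but-2-ynoate; 9 5-bromo-2-methylpent-2-ene
Product: 12 methyl (E)-2-(hydroxymethyl)-3,7-dimethylocta-2,6-dienoate (CH2OH cis to the 4-methylpent-3-enyl group), via Grignard reagent 10 (not isolated), via alkenylcopper 11 (not isolated)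
Conditions: 9, Mg, THF; CuBr·SMe2, −40 °C; 8, −78 °C; then CH2O (gas), −78 to −30 °C; aq. NH4Cl
Reagents that add atoms: formaldehyde, C=O
Why: Syn-carbocupration of the alkynoate places homoprenyl and copper cis, and the α-(methoxycarbonyl)alkenylcopper should keep its geometry at low temperature and be hydroxymethylated with retention (cuprate addition to an ynoate with electrophilic trapping).

Step 5
Reactants: 7 [2,4,6-trihydroxy-3,5-bis(3-methylbut-2-en-1-yl)phenyl][3-(tosyloxy)phenyl]methanone; 12 methyl (E)-2-(hydroxymethyl)-3,7-dimethylocta-2,6-dienoate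
Product: 13 methyl (E)-2-({3,5-dihydroxy-2,6-bis(3-methylbut-2-en-1-yl)-4-[3-(tosyloxy)benzoyl]phenoxy}methyl)-3,7-dimethylocta-2,6-dienoate
Conditions: PPh3, DIAD, THF, 0 °C to rt
Reagents that add atoms: none
Why: Mitsunobu etherification should engage the most acidic and only non-chelated phenol (4-OH; the 2- and 6-OH are hydrogen-bonded to the ketone) in SN2 displacement at the primary allylic carbinol, giving the O-alkyl and not a C-alkyl product.

Step 6
Reactants: 13 methyl (E)-2-({3,5-dihydroxy-2,6-bis(3-methylbut-2-en-1-yl)-4-[3-(tosyloxy)benzoyl]phenoxy}methyl)-3,7-dimethylocta-2,6-dienoate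
Product: 15 methyl 4-hydroxy-8-methyl-1,5-bis(3-methylbut-2-en-1-yl)-8-(4-methylpent-3-en-1-yl)-2,9-dioxo-3-[3-(tosyloxy)benzoyl]bicyclo[3.3.1]non-3-ene-7-carboxylate (C1/C5/C8 as in 25; ester on C7 axial), via Claisen product 14 (not isolated)
Conditions: Ni(OTf)2 (10 mol%), chiral N,N′-dioxide ligand (10 mol%), 4 Å MS, CH2Cl2, 35 °C; then DBU, rt
Reagents that add atoms: none
Why: Proposed new method: a chiral N,N′-dioxide–Ni(II) Lewis acid is expected to chelate the ether oxygen and the ester carbonyl of the 2-(methoxycarbonyl)allyl unit of 13, which polarises the aryl O–CH2 bond, accelerates the aromatic [3,3] Claisen shift onto one of the two homotopic prenyl-bearing ortho carbons (the only ortho positions) and lets the ligand choose the face of C8; the closest known reaction types are the thermal dearomative Claisen rearrangement of acylphloroglucinol allyl ethers and Lewis-acid-catalysed enantioselective Claisen rearrangements of chelating 2-alkoxycarbonyl allyl vinyl ethers and aryl allyl ethers. In the chair transition state the prenyl group on the ring carbon and the homoprenyl group of the (E)-alkene sit trans across the new C1–C8 bond, so C8 (set by the catalyst) fixes C1 and the vicinal quaternary pair should form with the relative configuration of the target. DBU then deprotonates the not-isolated 14, and the prenyl-bearing carbon C5 of the vinylogous enolate adds to the CH2 terminus of the α-methylene ester in a 6-endo-trig Michael addition, the known ring-closing mode of dearomatised acylphloroglucinols onto α-methylene carbonyl acceptors. This closes the ring C5–C6–C7–C8–C1–C9; C5 can only bond on the ring face that carries the C1 side chain, so its configuration is relayed from C1, and C7 is protonated without consequence because it is equilibrated in step 7. The step needs C-attack at C5 in preference to the aroyl-bearing C3 and to the enol oxygens: C3 is the more stabilised and more hindered centre, and O-adducts should revert under the reversible conditions.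

Step 7
Reactants: 15 methyl 4-hydroxy-8-methyl-1,5-bis(3-methylbut-2-en-1-yl)-8-(4-methylpent-3-en-1-yl)-2,9-dioxo-3-[3-(tosyloxy)benzoyl]bicyclo[3.3.1]non-3-ene-7-carboxylate
Product: 17 7-exo (equatorial) carbaldehyde corresponding to 15, via endo aldehyde 16 (not isolated)
Conditions: DIBAL-H (3 equiv), CH2Cl2, −78 °C; Rochelle salt; then DBU, PhMe, 50 °C
Reagents that add atoms: none
Why: DIBAL-H should stop at the aldehyde through the stable tetrahedral aluminate of the hindered ester while the β-triketone is masked as its aluminium enolate, and DBU then equilibrates C7 through the aldehyde enolate to the equatorial (exo) epimer, the expected thermodynamic one, which sets C7.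

Step 8
Reactants: 9 5-bromo-2-methylpent-2-ene; 18 lithium acetylide–ethylenediamine complex
Product: 19 6-methylhept-5-en-1-yne
Conditions: DMSO, 10 °C to rt
Reagents that add atoms: none
Why: SN2 alkylation of the acetylide by the primary homoallylic bromide.

Step 9
Reactants: 19 6-methylhept-5-en-1-yne
Product: 21 (E)-1-iodo-2,6-dimethylhepta-1,5-diene, via alkenylalane 20 (not isolated)
Conditions: Me3Al, Cp2ZrCl2 (cat.), CH2Cl2, rt; then I2, THF, −20 °C
Reagents that add atoms: trimethylaluminium, C[Al](C)C; iodine, II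
Why: Negishi zirconium-catalysed carboalumination adds methyl and aluminium syn (methyl to the internal carbon) and iodinolysis of the C–Al bond proceeds with retention, which fixes the (E)-alkene.

Step 10
Reactants: 17 7-exo carbaldehyde; 21 (E)-1-iodo-2,6-dimethylhepta-1,5-diene
Product: 23 4-O-acetyl 7-exo-[(E)-1-acetoxy-3,7-dimethylocta-2,6-dien-1-yl] compound (carbinol epimers), via allylic alcohol 22 (not isolated)
Conditions: CrCl2 (excess), NiCl2 (cat.), DMF–THF, rt; then Ac2O, pyridine, DMAP
Reagents that add atoms: acetic anhydride, CC(=O)OC(C)=O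
Why: Nozaki–Hiyama–Kishi coupling should add the alkenylchromium(III) species chemoselectively to the aldehyde with retention of alkene geometry in the presence of the ketones and the sulfonate, and acetylation of the carbinol (configuration inconsequential) and of the enol prepares the allylic leaving group.

Step 11
Reactants: 23 4-O-acetyl 7-exo-[(E)-1-acetoxy-3,7-dimethylocta-2,6-dien-1-yl] compound
Product: 24 4-O-acetyl-3′-O-tosyl derivative of 25
Conditions: Pd(PPh3)4 (5 mol%), Bu3SnH, THF, rt
Reagents that add atoms: none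
Why: Pd(0) ionises the allylic acetate and the tin hydride should deliver hydride to the less substituted, secondary allyl terminus C1′ (Tsuji–Trost-type hydrogenolysis), which leaves the trisubstituted (E)-alkene of the geranyl chain and removes the temporary oxygen.

Step 12
Reactants: 24 4-O-acetyl-3′-O-tosyl derivative of 25
Product: 25 CNP0285073.1
Conditions: KOH, MeOH–H2O, 50 °C; then aq. HCl
Reagents that add atoms: none
Why: Hydroxide cleaves the aryl tosylate at sulfur and the enol acetate at the acyl carbon, while the product is protected from retro-Claisen cleavage as its β-triketone enolate until acidification.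

**Compound list**

1 | 3-hydroxybenzoic acid | OC(=O)c1cccc(O)c1 | starting material
2 | 3-(tosyloxy)benzoic acid | Cc1ccc(cc1)S(=O)(=O)Oc1cccc(c1)C(O)=O | intermediate
3 | phloroglucinol (benzene-1,3,5-triol) | Oc1cc(O)cc(O)c1 | starting material
4 | 3-(tosyloxy)benzoyl chloride | Cc1ccc(cc1)S(=O)(=O)Oc1cccc(c1)C(Cl)=O | intermediate
5 | (2,4,6-trihydroxyphenyl)[3-(tosyloxy)phenyl]methanone | Cc1ccc(cc1)S(=O)(=O)Oc1cccc(c1)C(=O)c1c(O)cc(O)cc1O | intermediate
6 | prenyl bromide (1-bromo-3-methylbut-2-ene) | CC(C)=CCBr | starting material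
7 | [2,4,6-trihydroxy-3,5-bis(3-methylbut-2-en-1-yl)phenyl][3-(tosyloxy)phenyl]methanone | Cc1ccc(cc1)S(=O)(=O)Oc1cccc(c1)C(=O)c1c(O)c(CC=C(C)C)c(O)c(CC=C(C)C)c1O | intermediate
8 | methyl but-2-ynoate | CC#CC(=O)OC | starting material
9 | 5-bromo-2-methylpent-2-ene | CC(C)=CCCBr | starting material
10 | (4-methylpent-3-en-1-yl)magnesium bromide | CC(C)=CCC[Mg]Br | intermediate
11 | (E)-alkenylcopper from syn-addition to 8 (Cu cis to the 4-methylpent-3-enyl group) | [Cu]/C(C(=O)OC)=C(\CCC=C(C)C)C | intermediate
12 | methyl (E)-2-(hydroxymethyl)-3,7-dimethylocta-2,6-dienoate | OC/C(C(=O)OC)=C(\CCC=C(C)C)C | intermediate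
13 | methyl (E)-2-({3,5-dihydroxy-2,6-bis(3-methylbut-2-en-1-yl)-4-[3-(tosyloxy)benzoyl]phenoxy}methyl)-3,7-dimethylocta-2,6-dienoate | Cc1ccc(cc1)S(=O)(=O)Oc1cccc(c1)C(=O)c1c(O)c(CC=C(C)C)c(OC/C(C(=O)OC)=C(\CCC=C(C)C)C)c(CC=C(C)C)c1O | intermediate
14 | methyl 2-{2-[2,4-dihydroxy-1,5-bis(3-methylbut-2-en-1-yl)-6-oxo-3-(3-(tosyloxy)benzoyl)cyclohexa-2,4-dien-1-yl]-6-methylhept-5-en-2-yl}prop-2-enoate; ring C1 and side-chain C2 (core C1 and C8) configured as in 25 | OC1=C(CC=C(C)C)C(=O)[C@@](CC=C(C)C)(C(O)=C1C(=O)c3cccc(OS(=O)(=O)c4ccc(C)cc4)c3)[C@@](C(=C)C(=O)OC)(C)CCC=C(C)C | intermediate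
15 | methyl 4-hydroxy-8-methyl-1,5-bis(3-methylbut-2-en-1-yl)-8-(4-methylpent-3-en-1-yl)-2,9-dioxo-3-[3-(tosyloxy)benzoyl]bicyclo[3.3.1]non-3-ene-7-carboxylate; C1, C5, C8 as in 25, 8-methyl axial on the C9 face, ester on C7 axial (endo; configuration at C7 inconsequential) | COC(=O)[C@H]1C[C@]2(CC=C(C)C)C(=O)[C@@](CC=C(C)C)(C(=O)C(C(=O)c3cccc(OS(=O)(=O)c4ccc(C)cc4)c3)=C2O)[C@@]1(C)CCC=C(C)C | intermediate
16 | 7-endo (axial) carbaldehyde corresponding to 15 | O=C[C@H]1C[C@]2(CC=C(C)C)C(=O)[C@@](CC=C(C)C)(C(=O)C(C(=O)c3cccc(OS(=O)(=O)c4ccc(C)cc4)c3)=C2O)[C@@]1(C)CCC=C(C)C | intermediate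
17 | 7-exo (equatorial) carbaldehyde: 4-hydroxy-8-methyl-1,5-bis(3-methylbut-2-en-1-yl)-8-(4-methylpent-3-en-1-yl)-2,9-dioxo-3-[3-(tosyloxy)benzoyl]bicyclo[3.3.1]non-3-ene-7-carbaldehyde, all four ring stereocentres as in 25 | O=C[C@@H]1C[C@]2(CC=C(C)C)C(=O)[C@@](CC=C(C)C)(C(=O)C(C(=O)c3cccc(OS(=O)(=O)c4ccc(C)cc4)c3)=C2O)[C@@]1(C)CCC=C(C)C | intermediate
18 | lithium acetylide–ethylenediamine complex | [Li+].[C-]#C.NCCN | starting material
19 | 6-methylhept-5-en-1-yne | CC(C)=CCCC#C | intermediate
20 | (E)-(2,6-dimethylhepta-1,5-dien-1-yl)dimethylalane | C[Al](C)/C=C(\C)CCC=C(C)C | intermediate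
21 | (E)-1-iodo-2,6-dimethylhepta-1,5-diene | I/C=C(\C)CCC=C(C)C | intermediate
22 | 7-exo-[(E)-1-hydroxy-3,7-dimethylocta-2,6-dien-1-yl] analogue of 17 (carbinol epimers) | CC(C)=CCC/C(C)=C/C(O)[C@@H]1C[C@]2(CC=C(C)C)C(=O)[C@@](CC=C(C)C)(C(=O)C(C(=O)c3cccc(OS(=O)(=O)c4ccc(C)cc4)c3)=C2O)[C@@]1(C)CCC=C(C)C | intermediate
23 | allylic acetate and enol (O4) acetate of 22 | CC(C)=CCC/C(C)=C/C(OC(C)=O)[C@@H]1C[C@]2(CC=C(C)C)C(=O)[C@@](CC=C(C)C)(C(=O)C(C(=O)c3cccc(OS(=O)(=O)c4ccc(C)cc4)c3)=C2OC(C)=O)[C@@]1(C)CCC=C(C)C | intermediate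
24 | 4-O-acetyl-3′-O-tosyl derivative of 25 | CC(C)=CCC/C(C)=C/C[C@@H]1C[C@]2(CC=C(C)C)C(=O)[C@@](CC=C(C)C)(C(=O)C(C(=O)c3cccc(OS(=O)(=O)c4ccc(C)cc4)c3)=C2OC(C)=O)[C@@]1(C)CCC=C(C)C | intermediate
25 | CNP0285073.1: 7-exo-geranyl-4-hydroxy-3-(3-hydroxybenzoyl)-8-methyl-1,5-bis(3-methylbut-2-en-1-yl)-8-(4-methylpent-3-en-1-yl)bicyclo[3.3.1]non-3-ene-2,9-dione (8-methyl axial on the C9 face, 8-homoprenyl equatorial and trans to geranyl) | CC(C)=CCC/C(C)=C/C[C@@H]1C[C@]2(CC=C(C)C)C(=O)[C@@](CC=C(C)C)(C(=O)C(C(=O)c3cccc(O)c3)=C2O)[C@@]1(C)CCC=C(C)C | target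

**Step count.** 12 steps in total; the longest linear sequence is 9 steps (1, 2, 3, 5, 6, 7, 10, 11, 12).

**Steps most likely to fail**

Step 6 (Proposed new method). The Lewis acid may be sequestered by the hydroxy-ketone chelate, or it may ionise the ether to an ion pair that recombines without facial control, so that enantioselectivity is lost. Fallback with known chemistry: starting from 13, the uncatalysed thermal dearomative Claisen rearrangement (toluene, 110 °C) followed by DBU should give racemic 15, still with the C1/C8 relative configuration dictated by the chair transition state. The enantiomers are then separated by preparative chromatography on a chiral stationary phase; the enantiomer of 15 F1 is discarded and 15 re-enters the route.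

Step 4. The alkene geometry may erode because the alkenylcopper equilibrates through its allenoate form before the slow capture by formaldehyde. Fallback: starting from 8 and 9, the alkenylcopper 11 is quenched at −78 °C with iodine to give methyl (Z)-2-iodo-3,7-dimethylocta-2,6-dienoate F2, and Stille coupling with (tributylstannyl)methanol (Pd(PPh3)4, toluene, 80 °C) returns to 12.

Step 11. Hydride may be delivered to the tertiary allyl terminus (alkene transposition), or the alkene geometry may be lost through π–σ–π isomerisation of the allyl complex. Fallback: starting from 22, isolated from step 10 before acetylation, a radical Barton–McCombie deoxygenation replaces the palladium hydride step. 1,1′-Thiocarbonyldiimidazole gives the O-allylic imidazole-1-carbothioate of 22 F3; Bu3SnH/AIBN (toluene, 80 °C) then reduces it through the allyl radical, which takes hydrogen at its less hindered terminus, to the 3′-O-tosyl derivative of 25 F4; the conditions of step 12 convert this into 25.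

Further compounds
F1 | step 6 | enantiomer of 15 | COC(=O)[C@@H]1C[C@@]2(CC=C(C)C)C(=O)[C@](CC=C(C)C)(C(=O)C(C(=O)c3cccc(OS(=O)(=O)c4ccc(C)cc4)c3)=C2O)[C@]1(C)CCC=C(C)C
F2 | step 4 | methyl (Z)-2-iodo-3,7-dimethylocta-2,6-dienoate | I/C(C(=O)OC)=C(\CCC=C(C)C)C
F3 | step 11 | O-allylic imidazole-1-carbothioate of 22 | CC(C)=CCC/C(C)=C/C(OC(=S)n5ccnc5)[C@@H]1C[C@]2(CC=C(C)C)C(=O)[C@@](CC=C(C)C)(C(=O)C(C(=O)c3cccc(OS(=O)(=O)c4ccc(C)cc4)c3)=C2O)[C@@]1(C)CCC=C(C)C
F4 | step 11 | 3′-O-tosyl derivative of 25 | CC(C)=CCC/C(C)=C/C[C@@H]1C[C@]2(CC=C(C)C)C(=O)[C@@](CC=C(C)C)(C(=O)C(C(=O)c3cccc(OS(=O)(=O)c4ccc(C)cc4)c3)=C2O)[C@@]1(C)CCC=C(C)C
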